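**Retrosynthetic overview**
- The target is disconnected at the C2–OH bond (nucleophilic epoxidation, then epoxide-to-enol isomerisation) to 2-methoxy-6-docosyl-1,4-benzoquinone, and this at the quinone oxygen to 3-methoxy-5-docosylphenol. These two oxidations mirror the dihydroxylation and autoxidation of an O-methylated alkylresorcinol.
- 3-Methoxy-5-docosylphenol is disconnected by a decarboxylative C2→C7 aldol aromatisation (the alkylresorcinol-synthase mode) to an open-chain C29 tetraketide acid: a fatty acyl starter plus three acetate units, with the C3 oxygen already methylated.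
- The tetraketide is disconnected by a Claisen C–C bond between starter and extender units to methyl tricosanoate and 4-methoxy-6-methyl-2-pyrone, which serves as a masked triketide.
- Ring order: the only carbocycle is formed in step 1 from the acyclic tetraketide after the pyrone of the building block has been opened; no other ring is made.

Assumption: the target has no stereocentre, so it is made as the one achiral compound; the side chain is read as unbranched docosyl (22 carbons), and both starting materials are taken as catalogue compounds.

**Step 1**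
Reactants: 1 4-methoxy-6-methyl-2H-pyran-2-one (2.2 equiv); 2 methyl tricosanoate (1.0 equiv)
Product: 7 3-methoxy-5-docosylphenol, via lithiated pyrone 3 (not isolated), via ketopyrone 4 (not isolated), via open-chain tetraketide acid 5 (not isolated), via benzoic acid 6 (not isolated)
Conditions: LiN(i-Pr)2 (2.2 equiv), THF, −78 °C; add 2, −78 to 0 °C; then 2 M aq KOH, 40 °C; then THF distilled off, 6 M HCl to pH 1, 1,4-dioxane, 95 °C
Reagents that add atoms: none
Why: Proposed new method: LiN(i-Pr)2 removes a proton from the 6-methyl group (the vinylogous α-position of the lactone) to give dienolate 3, which undergoes Claisen acylation by 2 (the second equivalent of 3 deprotonates 4); hydroxide then opens the lactone to the carboxylate of 5, in which Claisen-type closure is impossible, so the C4-derived dienolate adds through C2 to the C7 ketone (the C2→C7 aldol of alkylresorcinol synthases), dehydration aromatises to 6, and acidification with heating removes CO2 by ipso-protonation of the ortho-methoxy/para-hydroxy acid; the closest known reactions are the acylation of pyrone anions with esters and the aqueous KOH cyclisation of tetraacetic lactone to orsellinic acid followed by its thermal decarboxylation, the untested part being the single-flask sequence with retention of the enol methyl ether.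

**Step 2**
Reactants: 7 3-methoxy-5-docosylphenol
Product: 8 2-methoxy-6-docosyl-1,4-benzoquinone
Conditions: K2[ON(SO3)2] (2.5 equiv), KH2PO4 buffer (pH 6), methyltrioctylammonium chloride (cat.), CH2Cl2/H2O, 25 °C
Reagents that add atoms: potassium nitrosodisulfonate, [K+].[K+].[O]N(S(=O)(=O)[O-])S(=O)(=O)[O-]
Why: Teuber oxidation: the phenoxyl radical formed by the first nitroxyl is trapped by a second one at the free para carbon (between the methoxy and alkyl groups), and loss of imidodisulfonate gives the para-quinone, as in the oxidation of 3-methoxy-5-pentylphenol to primin; the phase-transfer salt carries the oxidant to the lipophilic phenol.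

**Step 3**
Reactants: 8 2-methoxy-6-docosyl-1,4-benzoquinone
Product: 10 2-hydroxy-5-methoxy-3-docosyl-1,4-benzoquinone, via epoxyquinone 9 (not isolated)
Conditions: t-BuOOH (1.5 equiv, decane solution), DBU (0.2 equiv), CH2Cl2, 0 °C; then solvent removed, conc. H2SO4, 0 °C, 15 min; ice water
Reagents that add atoms: tert-butyl hydroperoxide, CC(C)(C)OO
Why: Weitz–Scheffer nucleophilic epoxidation occurs at the alkyl-bearing C5=C6 bond because the methoxy-bearing C2=C3 bond is a deactivated vinylogous ester, and acid-promoted opening of the epoxide with loss of the C5 proton (the menadione oxide to phthiocol isomerisation) gives the hydroxyquinone; the two transient stereocentres of racemic 9 are destroyed and the target is achiral.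

**Compound list**
1 | 4-methoxy-6-methyl-2H-pyran-2-one | COC1=CC(=O)OC(C)=C1 | starting material
2 | methyl tricosanoate | CCCCCCCCCCCCCCCCCCCCCCC(=O)OC | starting material
3 | 6-(lithiomethyl)-4-methoxy-2H-pyran-2-one (lithium dienolate of 1) | [Li]CC1=CC(OC)=CC(=O)O1 | intermediate
4 | 4-methoxy-6-(2-oxotetracosyl)-2H-pyran-2-one | COC1=CC(=O)OC(CC(=O)CCCCCCCCCCCCCCCCCCCCCC)=C1 | intermediate
5 | (2E)-3-methoxy-5,7-dioxononacos-2-enoic acid | OC(=O)/C=C(/OC)CC(=O)CC(=O)CCCCCCCCCCCCCCCCCCCCCC | intermediate
6 | 6-docosyl-4-hydroxy-2-methoxybenzoic acid | COc1cc(O)cc(CCCCCCCCCCCCCCCCCCCCCC)c1C(=O)O | intermediate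
7 | 3-methoxy-5-docosylphenol | COc1cc(O)cc(CCCCCCCCCCCCCCCCCCCCCC)c1 | intermediate
8 | 2-methoxy-6-docosyl-1,4-benzoquinone | COC1=CC(=O)C=C(CCCCCCCCCCCCCCCCCCCCCC)C1=O | intermediate
9 | 1-docosyl-3-methoxy-7-oxabicyclo[4.1.0]hept-3-ene-2,5-dione (5,6-epoxide of 8; racemic, cis-fused, one enantiomer written) | COC1=CC(=O)[C@H]2O[C@@]2(CCCCCCCCCCCCCCCCCCCCCC)C1=O | intermediate
10 | 2-hydroxy-5-methoxy-3-docosyl-1,4-benzoquinone | CCCCCCCCCCCCCCCCCCCCCCC1=C(O)C(=O)C=C(OC)C1=O | target

**Total step count:** 3. **Longest linear sequence:** 3.

**Steps most likely to fail, with fallbacks**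

1. Step 1 (most at risk). Hydroxide may strip the enol methyl ether, or the single-flask sequence may give mixtures. The fallback sets out from 2 and comes back at 7. Commercial triacetic acid lactone (4-hydroxy-6-methyl-2H-pyran-2-one) is deprotonated twice with LiN(i-Pr)2 (3.2 equiv in all) to dilithiated triacetic acid lactone F1. F1 is acylated at the methyl carbon by 2 to give, after acidification, 4-hydroxy-6-(2-oxotetracosyl)-2H-pyran-2-one F2, which is isolated. Aqueous KOH at 25 °C effects the C2→C7 aldol aromatisation to 2,4-dihydroxy-6-docosylbenzoic acid F3. Heating F3 in DMSO at 120 °C gives 5-docosylresorcinol F4. One of its two equivalent hydroxyls is then methylated (dimethyl sulfate 1.0 equiv, K2CO3, acetone; diether and unreacted diol separated and recycled) to give 7.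

2. Step 3. The methoxy group may be hydrolysed in strong acid, or the epoxide may open the wrong way. The fallback sets out from 8 and comes back at 10. Thiele–Winter acetoxylation (Ac2O, BF3·OEt2, 25 °C) adds acetate at C5, the position conjugated to the carbonyl that the methoxy group does not deactivate, and gives 1,2,4-triacetoxy-3-docosyl-5-methoxybenzene F5. Methanolysis (K2CO3, MeOH) under air liberates 3-docosyl-5-methoxybenzene-1,2,4-triol F6, which autoxidises in the same flask to 10.

3. Step 2. The para carbon is flanked by two substituents and the radical oxidation may stall in the two-phase system. The fallback sets out from 7 and comes back at 8. Nitrosation (NaNO2, AcOH/THF, 0 °C) at the same para carbon gives 3-methoxy-4-nitroso-5-docosylphenol F7 (quinone monoxime tautomer). Reduction with Na2S2O4 in aqueous THF gives 4-amino-3-methoxy-5-docosylphenol F8. Oxidation of F8 with FeCl3 in dilute HCl, with hydrolysis of the nitrogen, delivers 8.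

**Further compounds**
F1 | step 1 | dilithiated triacetic acid lactone (6-(lithiomethyl)-4-(lithiooxy)-2H-pyran-2-one) | [Li]CC1=CC(O[Li])=CC(=O)O1
F2 | step 1 | 4-hydroxy-6-(2-oxotetracosyl)-2H-pyran-2-one | O=C1C=C(O)C=C(CC(=O)CCCCCCCCCCCCCCCCCCCCCC)O1
F3 | step 1 | 2,4-dihydroxy-6-docosylbenzoic acid | OC(=O)c1c(O)cc(O)cc1CCCCCCCCCCCCCCCCCCCCCC
F4 | step 1 | 5-docosylresorcinol (5-docosylbenzene-1,3-diol) | Oc1cc(O)cc(CCCCCCCCCCCCCCCCCCCCCC)c1
F5 | step 3 | 1,2,4-triacetoxy-3-docosyl-5-methoxybenzene | CC(=O)Oc1cc(OC)c(OC(C)=O)c(CCCCCCCCCCCCCCCCCCCCCC)c1OC(C)=O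
F6 | step 3 | 3-docosyl-5-methoxybenzene-1,2,4-triol | COc1cc(O)c(O)c(CCCCCCCCCCCCCCCCCCCCCC)c1O
F7 | step 2 | 3-methoxy-4-nitroso-5-docosylphenol | COc1cc(O)cc(CCCCCCCCCCCCCCCCCCCCCC)c1N=O
F8 | step 2 | 4-amino-3-methoxy-5-docosylphenol | COc1cc(O)cc(CCCCCCCCCCCCCCCCCCCCCC)c1N
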